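The oxane is cut at C5–C6, the bond between the OCH2 carbon and the ring carbon that carries the side chain. C6, flanked by O1, is read as a formaldehyde oxocarbenium carbon and C5 as the γ-carbon of an allylsilane. One Lewis-acid event therefore closes the ring, relays the C2 configuration to C5 through a chair (2,5-trans) and leaves a vinyl group at C5. C2 and its α-methylene ester come from a catalytic asymmetric Morita–Baylis–Hillman (MBH) reaction, so the precursor is an acyclic MEM ether of an MBH adduct. The vinyl group is then joined by B-alkyl Suzuki coupling to an (E)-vinyl iodide that carries the remote carbinol.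

Key step: step 4

Assumption: step 1 is taken to give mainly the (E)-allylsilane; the minor (Z)-isomer is carried along, because both geometries lose this alkene in step 4 and give the same vinyl group.
Numbering used in the text: oxane O1, C2 (bears the acrylate unit), C5 (bears the side chain), C6 (OCH2). β-Isocupreidine is taken as a purchasable catalyst.

Step 1
Reactants: 1 pent-4-enal; 2 allyltrimethylsilane
Product: 3 (4E)-6-(trimethylsilyl)hex-4-enal
Conditions: second-generation Grubbs catalyst (2 mol %), 2 (3 equiv), CH2Cl2, 40 °C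
Reagents that add atoms: none
Why: Olefin cross-metathesis of a terminal alkene with excess allyltrimethylsilane is driven by loss of ethylene and tolerates the aldehyde; it should give mainly the E-alkene and forms no stereocenter.

Step 2
Reactants: 3 (4E)-6-(trimethylsilyl)hex-4-enal; 4 1,1,1,3,3,3-hexafluoropropan-2-yl prop-2-enoate
Product: 5 1,1,1,3,3,3-hexafluoropropan-2-yl (3R,6E)-3-hydroxy-2-methylidene-8-(trimethylsilyl)oct-6-enoate
Conditions: β-isocupreidine (10 mol %), 4 (1.3 equiv), DMF, −55 °C
Reagents that add atoms: none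
Why: Catalytic asymmetric Morita–Baylis–Hillman reaction: the quinuclidine nitrogen adds to the activated fluorinated acrylate and the phenol of the catalyst hydrogen-bonds the aldolate, which fixes the aldehyde face and should set the carbinol (future C2) as R under catalyst control, as is usual for unbranched aliphatic aldehydes.

Step 3
Reactants: 5 1,1,1,3,3,3-hexafluoropropan-2-yl (3R,6E)-3-hydroxy-2-methylidene-8-(trimethylsilyl)oct-6-enoate
Product: 6 1,1,1,3,3,3-hexafluoropropan-2-yl (3R,6E)-3-[(2-methoxyethoxy)methoxy]-2-methylidene-8-(trimethylsilyl)oct-6-enoate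
Conditions: MEMCl (2 equiv), iPr2NEt (3 equiv), CH2Cl2, 0 °C → rt
Reagents that add atoms: 2-methoxyethoxymethyl chloride (MEMCl), COCCOCCl
Why: O-Alkylation of the hindered allylic alcohol with the reactive α-chloro ether under a non-nucleophilic amine base (MEM protection) leaves the active ester, the allylsilane and the carbinol configuration untouched; the acetal CH2 installed here becomes C6.

Step 4
Reactants: 6 1,1,1,3,3,3-hexafluoropropan-2-yl (3R,6E)-3-[(2-methoxyethoxy)methoxy]-2-methylidene-8-(trimethylsilyl)oct-6-enoate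
Product: 8 1,1,1,3,3,3-hexafluoropropan-2-yl 2-[(2R,5R)-5-ethenyloxan-2-yl]prop-2-enoate, via O-methylene oxocarbenium ion 7 (not isolated)
Conditions: TiCl4 (2.2 equiv), 2,6-di-tert-butyl-4-methylpyridine (0.5 equiv), CH2Cl2, −78 °C; aq NaHCO3
Reagents that add atoms: none
Why: TiCl4 chelates the two outer oxygens of the MEM group and expels 2-methoxyethoxide, which unmasks the O-methylene oxocarbenium ion 7; its carbon (future C6) is attacked by the γ-carbon of the allylsilane (future C5) in an SE2' process, and the β-silyl cation loses the silyl group to chloride to leave the vinyl group. The closest known reaction type is the acetal-initiated intramolecular Hosomi–Sakurai (allylsilane–oxocarbenium) cyclization of MEM ethers to 3-vinyl oxanes. The six-membered ring closes endo with respect to the C=O+ bond (6-endo-trig) and exo with respect to the allylsilane alkene. The new stereocenter C5 is controlled by C2 through a chair-like transition state in which the C2 substituent and the C5 alkenyl arm are both pseudo-equatorial, which should give the 2,5-trans (2R,5R) ring from either alkene geometry. The step needs ionization on the MEM side of the acetal (secured by chelation and by the electron-poor allylic C2–O bond) and attack on the oxocarbenium ion in preference to the acrylate (secured by the far higher electrophilicity of the cation at −78 °C and the weak Lewis basicity of the fluorinated ester); the hindered pyridine suppresses protodesilylation.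

Step 5
Reactants: 9 pent-4-yn-1-ol
Product: 11 (4E)-5-iodo-4-methylpent-4-en-1-ol, via alkenylalane 10 (not isolated)
Conditions: Me3Al (3 equiv), Cp2ZrCl2 (0.25 equiv), CH2Cl2, 0 °C → rt; then I2, THF, −30 → 0 °C; aq K2CO3
Reagents that add atoms: trimethylaluminium (Me3Al), C[Al](C)C; iodine, II
Why: Negishi zirconium-catalysed carboalumination adds methyl and aluminium syn across the alkyne with the metal at the terminus (the hydroxyl is carried as its aluminium alkoxide), and iodinolysis of the C–Al bond with retention gives the (E)-iodoalkene.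

Step 6
Reactants: 11 (4E)-5-iodo-4-methylpent-4-en-1-ol
Product: 12 (4E)-5-iodo-4-methylpent-4-enal
Conditions: TEMPO (10 mol %), PhI(OAc)2 (1.1 equiv), CH2Cl2, rt
Reagents that add atoms: none
Why: TEMPO-catalysed oxidation of the primary alcohol stops at the aldehyde and does not touch the vinyl iodide.

Step 7
Reactants: 12 (4E)-5-iodo-4-methylpent-4-enal
Product: 13 racemic (6E)-7-iodo-2,6-dimethylhepta-1,6-dien-3-ol
Conditions: CH2=C(CH3)MgBr (1.2 equiv), THF, −78 → 0 °C; aq NH4Cl
Reagents that add atoms: isopropenylmagnesium bromide, CC(=C)[Mg]Br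
Why: Grignard 1,2-addition to the aldehyde; the carbinol is deliberately racemic because it is erased in step 8.

Step 8
Reactants: 13 racemic (6E)-7-iodo-2,6-dimethylhepta-1,6-dien-3-ol
Product: 15 ethyl (4E,8E)-9-iodo-4,8-dimethylnona-4,8-dienoate, via allyl ketene acetal 14 (not isolated)
Conditions: MeC(OEt)3 (6 equiv), EtCO2H (0.1 equiv), 140 °C, EtOH distilled off
Reagents that add atoms: triethyl orthoacetate, CC(OCC)(OCC)OCC
Why: Johnson–Claisen orthoester rearrangement: the ketene acetal rearranges through a chair with the carbinol substituent equatorial, which converts the isopropenyl carbinol into the (E)-trisubstituted alkene with a two-carbon ester extension.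

Step 9
Reactants: 15 ethyl (4E,8E)-9-iodo-4,8-dimethylnona-4,8-dienoate
Product: 17 (6E,10E)-11-iodo-2,6,10-trimethylundeca-1,6,10-trien-3-one, via Weinreb amide 16 (not isolated)
Conditions: MeNH(OMe)·HCl (1.5 equiv), iPrMgCl (3.0 equiv), THF, −20 °C; then CH2=C(CH3)MgBr (2.5 equiv), 0 °C; inverse quench into cold 1 M HCl
Reagents that add atoms: isopropenylmagnesium bromide, CC(=C)[Mg]Br
Why: Magnesium-amide aminolysis of the ester gives the Weinreb amide, and Grignard addition in the same flask gives a chelated tetrahedral intermediate that holds until the acidic quench and so stops at the isopropenyl ketone (Weinreb ketone synthesis); the amine is released again.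

Step 10
Reactants: 17 (6E,10E)-11-iodo-2,6,10-trimethylundeca-1,6,10-trien-3-one
Product: 18 (3R,6E,10E)-11-iodo-2,6,10-trimethylundeca-1,6,10-trien-3-ol
Conditions: (S)-2-methyl-CBS-oxazaborolidine (0.2 equiv), catecholborane (1.5 equiv), toluene, −78 °C; MeOH, then aq NaOH wash
Reagents that add atoms: none
Why: Corey–Bakshi–Shibata reduction: the ketone binds the (S)-oxazaborolidine with the isopropenyl group as the large substituent, and hydride from the coordinated borane is delivered to the face that should give the R carbinol; catecholborane at −78 °C does not hydroborate the alkenes.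

Step 11
Reactants: 8 1,1,1,3,3,3-hexafluoropropan-2-yl 2-[(2R,5R)-5-ethenyloxan-2-yl]prop-2-enoate; 18 (3R,6E,10E)-11-iodo-2,6,10-trimethylundeca-1,6,10-trien-3-ol
Product: 20 2-[(2R,5S)-5-[(3E,7E,11R)-11-hydroxy-4,8,12-trimethyltrideca-3,7,12-trien-1-yl]oxan-2-yl]prop-2-enoic acid (CNP0167023.2), via B-alkyl-9-BBN borane 19 (not isolated)
Conditions: 8 (1.3 equiv), 9-BBN (0.95 equiv per 8), THF, 0 °C → rt; then 18 (1.0 equiv), Pd(dppf)Cl2 (5 mol %), AsPh3 (10 mol %), 3 M aq NaOH (5 equiv), DMF, rt; then 1 M HCl, 0 °C, to pH 3–4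
Reagents that add atoms: sodium hydroxide in water, [Na+].[OH-]
Why: 9-BBN should hydroborate the electron-rich monosubstituted vinyl group anti-Markovnikov in preference to the electron-poor acrylate, and B-alkyl Suzuki–Miyaura coupling (oxidative addition of zerovalent palladium into the vinyl iodide, hydroxide-assisted transmetalation, reductive elimination) joins the side chain with retention of E geometry while the same aqueous NaOH saponifies the activated hexafluoroisopropyl ester; no stereocenter is formed or touched.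

Compound list
1 | pent-4-enal | C=CCCC=O | starting material
2 | allyltrimethylsilane | C=CC[Si](C)(C)C | starting material
3 | (4E)-6-(trimethylsilyl)hex-4-enal | C[Si](C)(C)C/C=C/CCC=O | intermediate
4 | 1,1,1,3,3,3-hexafluoropropan-2-yl prop-2-enoate | C=CC(=O)OC(C(F)(F)F)C(F)(F)F | starting material
5 | 1,1,1,3,3,3-hexafluoropropan-2-yl (3R,6E)-3-hydroxy-2-methylidene-8-(trimethylsilyl)oct-6-enoate | C[Si](C)(C)C/C=C/CC[C@H](C(=C)C(=O)OC(C(F)(F)F)C(F)(F)F)O | intermediate
6 | 1,1,1,3,3,3-hexafluoropropan-2-yl (3R,6E)-3-[(2-methoxyethoxy)methoxy]-2-methylidene-8-(trimethylsilyl)oct-6-enoate | C[Si](C)(C)C/C=C/CC[C@H](C(=C)C(=O)OC(C(F)(F)F)C(F)(F)F)OCOCCOC | intermediate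
7 | O-methylene oxocarbenium ion derived from 6 (R–O+=CH2) | C[Si](C)(C)C/C=C/CC[C@H](C(=C)C(=O)OC(C(F)(F)F)C(F)(F)F)[O+]=C | intermediate
8 | 1,1,1,3,3,3-hexafluoropropan-2-yl 2-[(2R,5R)-5-ethenyloxan-2-yl]prop-2-enoate | C=C[C@H]1CC[C@H](C(=C)C(=O)OC(C(F)(F)F)C(F)(F)F)OC1 | intermediate
9 | pent-4-yn-1-ol | C#CCCCO | starting material
10 | dimethylaluminium (4E)-5-(dimethylalumanyl)-4-methylpent-4-en-1-olate | C[Al](C)OCCC/C(C)=C/[Al](C)C | intermediate
11 | (4E)-5-iodo-4-methylpent-4-en-1-ol | OCCC/C(C)=C/I | intermediate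
12 | (4E)-5-iodo-4-methylpent-4-enal | O=CCC/C(C)=C/I | intermediate
13 | racemic (6E)-7-iodo-2,6-dimethylhepta-1,6-dien-3-ol | C=C(C)C(O)CC/C(C)=C/I | intermediate
14 | racemic (6E)-3-[(1-ethoxyethenyl)oxy]-7-iodo-2,6-dimethylhepta-1,6-diene | C=C(OCC)OC(CC/C(C)=C/I)C(C)=C | intermediate
15 | ethyl (4E,8E)-9-iodo-4,8-dimethylnona-4,8-dienoate | CCOC(=O)CC/C(C)=C/CC/C(C)=C/I | intermediate
16 | (4E,8E)-9-iodo-N-methoxy-N,4,8-trimethylnona-4,8-dienamide | CON(C)C(=O)CC/C(C)=C/CC/C(C)=C/I | intermediate
17 | (6E,10E)-11-iodo-2,6,10-trimethylundeca-1,6,10-trien-3-one | C=C(C)C(=O)CC/C(C)=C/CC/C(C)=C/I | intermediate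
18 | (3R,6E,10E)-11-iodo-2,6,10-trimethylundeca-1,6,10-trien-3-ol | C=C(C)[C@H](O)CC/C(C)=C/CC/C(C)=C/I | intermediate
19 | 1,1,1,3,3,3-hexafluoropropan-2-yl 2-[(2R,5S)-5-[2-(9-borabicyclo[3.3.1]nonan-9-yl)ethyl]oxan-2-yl]prop-2-enoate | C1CCC2CCCC1B2CC[C@H]3CC[C@H](C(=C)C(=O)OC(C(F)(F)F)C(F)(F)F)OC3 | intermediate
20 | 2-[(2R,5S)-5-[(3E,7E,11R)-11-hydroxy-4,8,12-trimethyltrideca-3,7,12-trien-1-yl]oxan-2-yl]prop-2-enoic acid | C=C(C)[C@H](O)CC/C(C)=C/CC/C(C)=C/CC[C@H]1CC[C@H](C(=C)C(=O)O)OC1 | target

Total step count: 11. Longest linear sequence: 7 steps (steps 5–11, from pent-4-yn-1-ol 9); the ring fragment takes 4 steps (steps 1–4) before the union.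

Steps most likely to fail

Step 4. The acetal may ionize at the wrong oxygen, so that the MEM group is simply lost. The allylsilane may be protodesilylated before the ring closes. The Lewis acid or chloride may attack the activated acrylate. The fallback sets out from 5. Pummerer-type O-alkylation with Me2S and dibenzoyl peroxide (MeCN, 0 °C) should give 1,1,1,3,3,3-hexafluoropropan-2-yl (3R,6E)-2-methylidene-3-[(methylsulfanyl)methoxy]-8-(trimethylsilyl)oct-6-enoate F1. S-Methylation with MeOTf in the presence of 2,6-di-tert-butyl-4-methylpyridine (CH2Cl2, 0 °C) makes dimethyl sulfide the only possible leaving group. The same oxocarbenium ion 7 then forms without a chelating metal halide and closes to 8, where the route is rejoined.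

Step 11. 9-BBN may hydroborate or conjugatively reduce the activated acrylate, and hydroxide may add to it during the coupling. The fallback sets out from 8. Base-catalysed conjugate addition of thiophenol (PhSH, cat. Et3N, CH2Cl2, 0 °C) masks the acrylate as 1,1,1,3,3,3-hexafluoropropan-2-yl 2-[(2R,5R)-5-ethenyloxan-2-yl]-3-(phenylsulfanyl)propanoate F2; both epimers at the new α-carbon are used, since that center is erased later. 9-BBN then meets only the vinyl group and gives 1,1,1,3,3,3-hexafluoropropan-2-yl 2-[(2R,5S)-5-[2-(9-borabicyclo[3.3.1]nonan-9-yl)ethyl]oxan-2-yl]-3-(phenylsulfanyl)propanoate F3. Coupling with 18 under the palladium and aqueous NaOH conditions of step 11, with saponification in the same flask, gives 2-[(2R,5S)-5-[(3E,7E,11R)-11-hydroxy-4,8,12-trimethyltrideca-3,7,12-trien-1-yl]oxan-2-yl]-3-(phenylsulfanyl)propanoic acid F4. NaIO4 (MeOH/H2O, 0 °C) oxidizes only the sulfide, to 3-(benzenesulfinyl)-2-[(2R,5S)-5-[(3E,7E,11R)-11-hydroxy-4,8,12-trimethyltrideca-3,7,12-trien-1-yl]oxan-2-yl]propanoic acid F5. Thermal syn-elimination (toluene, 90 °C, CaCO3) restores the α-methylene acid and returns to the route at 20.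

Step 9. The one-flask sequence may give incomplete amide formation or over-addition. The liberated N,O-dimethylhydroxylamine may add to the sensitive isopropenyl ketone on quenching, and the enone may polymerize. The fallback sets out from 15 and avoids the enone altogether. iBu2AlH (CH2Cl2, −78 °C) gives (4E,8E)-9-iodo-4,8-dimethylnona-4,8-dienal F6. Addition of CH2=C(CH3)MgBr (THF, −78 °C) gives racemic (6E,10E)-11-iodo-2,6,10-trimethylundeca-1,6,10-trien-3-ol F7. Sharpless kinetic resolution (Ti(OiPr)4, L-(+)-diisopropyl tartrate, tBuOOH 0.6 equiv, 4 Å sieves, CH2Cl2, −20 °C) should epoxidize the S enantiomer faster, to (1S,4E,8E)-9-iodo-4,8-dimethyl-1-[(2R)-2-methyloxiran-2-yl]nona-4,8-dien-1-ol F8. The unreacted R alcohol is 18, where the route is rejoined; this also bypasses step 10.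

Further compounds
F1 | step 4 | 1,1,1,3,3,3-hexafluoropropan-2-yl (3R,6E)-2-methylidene-3-[(methylsulfanyl)methoxy]-8-(trimethylsilyl)oct-6-enoate | C[Si](C)(C)C/C=C/CC[C@H](C(=C)C(=O)OC(C(F)(F)F)C(F)(F)F)OCSC
F2 | step 11 | 1,1,1,3,3,3-hexafluoropropan-2-yl 2-[(2R,5R)-5-ethenyloxan-2-yl]-3-(phenylsulfanyl)propanoate (both epimers at the α-carbon) | C=C[C@H]1CC[C@H](C(CSc2ccccc2)C(=O)OC(C(F)(F)F)C(F)(F)F)OC1
F3 | step 11 | 1,1,1,3,3,3-hexafluoropropan-2-yl 2-[(2R,5S)-5-[2-(9-borabicyclo[3.3.1]nonan-9-yl)ethyl]oxan-2-yl]-3-(phenylsulfanyl)propanoate | C1CCC2CCCC1B2CC[C@H]3CC[C@H](C(CSc4ccccc4)C(=O)OC(C(F)(F)F)C(F)(F)F)OC3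
F4 | step 11 | 2-[(2R,5S)-5-[(3E,7E,11R)-11-hydroxy-4,8,12-trimethyltrideca-3,7,12-trien-1-yl]oxan-2-yl]-3-(phenylsulfanyl)propanoic acid | C=C(C)[C@H](O)CC/C(C)=C/CC/C(C)=C/CC[C@H]1CC[C@H](C(CSc2ccccc2)C(=O)O)OC1
F5 | step 11 | 3-(benzenesulfinyl)-2-[(2R,5S)-5-[(3E,7E,11R)-11-hydroxy-4,8,12-trimethyltrideca-3,7,12-trien-1-yl]oxan-2-yl]propanoic acid | C=C(C)[C@H](O)CC/C(C)=C/CC/C(C)=C/CC[C@H]1CC[C@H](C(CS(=O)c2ccccc2)C(=O)O)OC1
F6 | step 9 | (4E,8E)-9-iodo-4,8-dimethylnona-4,8-dienal | O=CCC/C(C)=C/CC/C(C)=C/I
F7 | step 9 | racemic (6E,10E)-11-iodo-2,6,10-trimethylundeca-1,6,10-trien-3-ol | C=C(C)C(O)CC/C(C)=C/CC/C(C)=C/I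
F8 | step 9 | (1S,4E,8E)-9-iodo-4,8-dimethyl-1-[(2R)-2-methyloxiran-2-yl]nona-4,8-dien-1-ol | C[C@@]1(CO1)[C@@H](O)CC/C(C)=C/CC/C(C)=C/I
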